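When a flask is slow, you can ask how its rate follows what is left in it.

- blue: starting material 0.083 M; second substrate 0.083 M; gas 25 mM (held); free catalyst 0.83 mM; the very flask that is asked about, followed so far
- flask: starting material 0.083 M; second substrate 0.0830 M; gas 25 mM (held); free catalyst 0.83 mM

blue run (percent of the starting material charged)

| time / s | target / % | starting material / % |
|---|---|---|
| 10.0 | 6.9 | 92.6 |
| 12.0 | 8.9 | 90.0 |
| 20.0 | 18.6 | 81.3 |
| 25.0 | 23.8 | 75.4 |
| 40.0 | 40.4 | 58.5 |
| 60.0 | 60.7 | 39.5 |
| 90.0 | 83.1 | 17.0 |

(each reading ± 0.3 percentage points)

- at the start none of the gas is in solution
- no earlier run changes the charge of free catalyst; that part of a forecast is a guess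
- no earlier run changes the charge of second substrate; that part of a forecast is a guess

1. apparent order in second substrate when 20 % of the starting material are converted (percent change of the rate of making target for one percent more second substrate charged)
2. factor on the rate of making target when 20 % of the starting material are converted if free catalyst is charged twice over

The blue run and the flask asked about hold the same charges, so the blue run is this flask, read up to 90.0 s, where the last reading shows 17.0 % of the starting material. In the blue run, target grows by 0.0115 s⁻¹ of the charge between 12.0 s and 25.0 s, and by 0.00747 s⁻¹ between 60.0 s and 90.0 s. Meanwhile the starting material left in the blue run, taken as the mean of each pair of readings, drops from 82.7 % to 28.3 % of the charge, so the rate of the blue run falls less than its starting material does.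

Now set up a scale. A rate blind to what the flask holds scores zero, and a rate proportional to it scores one. The logarithm of the rate ratio over that of the ratio of what is left, an apparent order along the run, I call the chemical share, and the readings give 0.399.

If the rate follows catalyst with that same share, doubling the catalyst gives my factor of 1.32. The equal charges of second substrate were never varied, so I put its order at zero, give or take the share. The forecast says 0.15 (−0.05 to 0.35) for the order in second substrate and 1.2 (1.08 to 1.6) for the factor on doubling free catalyst, holding that “the reaction is largely gas-transfer limited”.

The simulation gives −0.18 for the order and 1.29 for the factor, so the order lies below the forecast's range.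

    starting material + free catalyst ⇌ catalyst intermediate A (K = 300 M⁻¹, k = 2000 M⁻¹ s⁻¹)
    reagent + catalyst intermediate A → free catalyst + target (k = 150 M⁻¹ s⁻¹)
    second substrate + free catalyst ⇌ catalyst intermediate B (K = 7.00 M⁻¹, k = 990 M⁻¹ s⁻¹)
    reagent + catalyst intermediate B → free catalyst + second product (k = 110 M⁻¹ s⁻¹)
    second substrate + catalyst intermediate B → spent catalyst (k = 2.70 M⁻¹ s⁻¹)
    gas ⇌ reagent, rate k6*(csat - [reagent]) (kL = 0.0690 s⁻¹)

At the start of the flask, free catalyst went to starting material 2.0 times as fast as to second substrate, forward steps alone, and later reagent meeting catalyst intermediate A did half of its turnover up to 8.00 min by 0.789 min, while spent catalyst reached 30.5 % of the catalyst charged at 0.800 min; if the rate follows catalyst with the chemical share, the 69.5 % not spent is a factor of 0.865 on the rate. By 4.00 min spent catalyst in the flask stood at >99.9 % of the catalyst charged and target at 96.5 %, and at 80.0 min starting material still stood at 3.54 %.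

The earlier runs and the new flask stem from a simulated flask with constants of no real substance; noise was put on by code.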